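Compare the nucleophile charged with the nucleophile free on average during the run: the reckoning below turns on the gap between them.

    electrophile ⇌ dormant form (K1 = 0.48, k1 = 0.23 s⁻¹)
    nucleophile + acid set free ⇌ protonated nucleophile, settled at all times (K2 = 2.5 × 10⁵ M⁻¹)
    gas ⇌ free base, rate k3*(csat - [free base]) (k3 = 0.37 s⁻¹, csat = 0.58 mM)
    acid set free + free base ⇌ salt of the base, settled at all times (K4 = 2.6 × 10⁷ M⁻¹)
    electrophile + nucleophile → acid set free + target (k5 = 130 M⁻¹ s⁻¹)
    free base + target → over-reaction product (k6 = 1000 M⁻¹ s⁻¹)

| setting | west | south | north |
|---|---|---|---|
| electrophile | 2.0 mM | 2.0 mM | 2.0 mM |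
| nucleophile | 1.10 equiv | 1.40 equiv | 1.80 equiv |
| gas | 0.58 mM (held) | 0.58 mM (held) | 0.58 mM (held) |
| time | 4.0 s | 4.0 s | 4.0 s |

- part of the electrophile that has reacted at the end, west
- part of the electrophile that has reacted at the end, south
- part of the electrophile that has reacted at the end, north
- what raising the equivalents of nucleophile from its lowest to its highest value here does to the part of the electrophile that has reacted (changes below 5 percentage points count as none) (no change / it falls / it rises)

- at the start none of free base is dissolved
- what has gone from electrophile into another species counts as reacted, even if it can come back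
- run time (west): 4.0 s

1. Treat electrophile and dormant form as one pool, because their relaxation half-life by that exchange alone, 0.977 s in west, is short against the run, 4.0 s. Take f, the share of the pool that is free electrophile, as 67.6 %.

2. Let B̄ be the mean free nucleophile and k the constant 130 M⁻¹ s⁻¹. The pool then decays pseudo-first-order, and the target step turns over X = c(1 − exp(−k·f·B̄·t)), with c the electrophile charged and t the time. For west, hold B̄ at the charge, 2.20 mM, which gives X = 1.08 mM.

3. Put that back. Each turnover takes one nucleophile, so the mean of start and end is 1.66 mM, and X becomes 0.884 mM.

4. Reforge the weak link, the acid, since each turnover also frees one. Count the gas feed, G = k₃·csat·t with k₃ the transfer coefficient, as cover: G = 0.858 mM. Assume that acid beyond G protonates a further nucleophile. So B̄ = charge − (X + X − G)/2, the mean free nucleophile 1.74 mM for west.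

5. Electrophile reacted is 1 − f·exp(−k·f·B̄·t), so I commit to 63.4 % for west. The same chain gives X of 1.07 mM in south and 1.27 mM in north. Then B̄ is 2.16 mM in south and 2.76 mM in north, and the reacted parts are 68.4 % and 74.4 %.

The forecast says 70.8 %, 76.2 % and 82 %, and it rises, with “free nucleophile, which stays near 2–3 mM”. It stands higher than my west figure.

The simulation gives 63.8 %, 69.4 % and 75.7 %: it rises, by 12 percentage points. The forecast's figures are what the nucleophile held at its charge gives.

West ended with 52 % of its nucleophile free, a start-to-end mean of 1.67 mM against the reckoned 1.74 mM. Now take the neighbour with 3.4 mM of electrophile, equivalents and time as in west. Scaling 1.74 mM with the charge gives 2.97 mM and X = 2.20 mM, which is above G. Put back, this X makes the reckoned B̄ 1.97 mM, and the reckoned reacted part comes to 66.2 %. The simulated neighbour gives 68.3 %, with 0.924 mM of protonated nucleophile against 0.169 mM in west.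

The rate constants are made up; the flask was simulated.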